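**Strategy.** The route rests on cutting the C1–C2 bond of the cyclopentane, the bond between the two adjacent methyl-bearing quaternary ring carbons. C1 is α to the ring acyl carbon (carboxyl level) and C2 carries a chain that can start as an alkenyl group, which is the pattern an ester-enolate Claisen leaves behind. A nine-membered (Z)-allylic lactone, (9R)-3,7,9-trimethyloxacyclonon-7-en-2-one, is converted into its silyl ketene acetal. One transannular [3,3] shift then contracts the ring, closes the cyclopentane and sets both quaternary centres, with the absolute sense relayed from the carbinol carbon. The acid and propenyl handles then grow into the two ketone side chains.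

Key step: step 6

Remark: lactone 9 is made and used as the mixture of C3 epimers because enolisation in step 6 removes that centre, so its SMILES leaves C3 open; the enol ether geometry (step 9) and the carbinol centres of steps 12 and 20 are likewise carried as mixtures because later steps destroy them.

**Step 1**
Reactants: 1 5-chloropentan-2-one
Product: 2 5-chloro-2-methylpent-1-ene
Conditions: Ph3PCH3Br, KOtBu, THF, 0 °C → rt
Reagents that add atoms: methyltriphenylphosphonium bromide, C[P+](c1ccccc1)(c1ccccc1)c1ccccc1.[Br-]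
Why: Wittig methylenation: the pre-formed unstabilised ylide adds to the ketone carbonyl faster than it deprotonates it at 0 °C, and the primary chloride is not displaced under these conditions.

**Step 2**
Reactants: 2 5-chloro-2-methylpent-1-ene; 3 diethyl methylmalonate
Product: 4 diethyl 2-methyl-2-(4-methylpent-4-enyl)propanedioate
Conditions: NaOEt, EtOH, NaI (cat.), reflux
Reagents that add atoms: none
Why: Malonic ester alkylation: the sodium enolate of 3 displaces the primary halide by SN2 after in situ chloride–iodide (Finkelstein) exchange, and the 1,1-disubstituted alkene is inert to ethoxide.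

**Step 3**
Reactants: 4 diethyl 2-methyl-2-(4-methylpent-4-enyl)propanedioate
Product: 6 2,6-dimethylhept-6-enoic acid (racemic), via malonic diacid 5 (not isolated)
Conditions: KOH, EtOH/H2O, reflux; HCl (aq), 0 °C; crude diacid, neat, 160 °C
Reagents that add atoms: potassium hydroxide, [K+].[OH-]
Why: Saponification of the hindered diester followed by thermal decarboxylation of the malonic acid through its cyclic six-membered transition state should give the acid; the α-centre forms as a racemate, which does not matter because step 6 planarises it.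

**Step 4**
Reactants: 6 2,6-dimethylhept-6-enoic acid; 7 (R)-but-3-en-2-ol
Product: 8 (2R)-but-3-en-2-yl 2,6-dimethylhept-6-enoate (both epimers at the acyl α-carbon)
Conditions: DCC, DMAP (cat.), CH2Cl2, 0 °C → rt
Reagents that add atoms: none
Why: Steglich esterification activates the acid, so the alcohol reacts through oxygen with its C–O bond intact and the R carbinol configuration is retained.

**Step 5**
Reactants: 8 (2R)-but-3-en-2-yl 2,6-dimethylhept-6-enoate
Product: 9 (9R,7Z)-3,7,9-trimethyloxacyclonon-7-en-2-one (C3 epimers)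
Conditions: Grubbs II (10 mol %), PhMe (1 mM, slow addition of 8), 80 °C
Reagents that add atoms: none
Why: Ring-closing metathesis of the monosubstituted alkene onto the 1,1-disubstituted one releases ethene and is favoured by high dilution; a nine-membered ring can hold the new trisubstituted alkene only in the ring-cis (Z) geometry.

**Step 6**
Reactants: 9 (9R,7Z)-3,7,9-trimethyloxacyclonon-7-en-2-one
Product: 12 (1R,2R)-1,2-dimethyl-2-[(E)-prop-1-enyl]cyclopentane-1-carboxylic acid, via TBS ketene acetal 10 (not isolated), via TBS ester 11 (not isolated)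
Conditions: LDA, THF, −78 °C; TBSCl, DMPU, −78 °C → rt; PhMe, 105 °C; then 1 M HCl, THF, rt
Reagents that add atoms: none
Why: LDA removes the C3 proton of either epimer and O-silylation gives the cyclic ketene acetal 10, whose enol geometry is locked by the ring; on heating, a concerted suprafacial [3,3] shift joins C3 to C7 while the C9–O1 bond breaks and the C8=C9 alkene forms, contracting the ring to silyl ester 11, which mild acid hydrolyses to 12. The closest known reaction type is the transannular Ireland–Claisen (ester-enolate Claisen) ring contraction of unsaturated medium-ring lactones, and vicinal quaternary carbons are an established outcome of Ireland–Claisen rearrangements. The cyclopentane is closed by transannular C3–C7 bond formation, formally a 5-exo-trig attack of the enol carbon on C7 with both π bonds exocyclic to the new ring. The relative configuration of the new C1 and C2 is dictated by the boat-shaped transition state, the only one in which the C4–C6 tether can reach both termini, so the two methyls, and likewise carboxyl and alkenyl, should come out cis. The absolute configuration of both centres is controlled by the (9R) carbinol carbon: its methyl takes the outside position to avoid allylic 1,3-strain with C6 across the Z-alkene, so C3 is delivered to one face of C7 and the propenyl group is E. The step needs facial (hence enantio-) selectivity, secured by that stereocentre and the Z geometry; any Z-propenyl isomer, which would carry the antipodal ring, is removed by argentation chromatography before step 8.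

**Step 7**
Reactants: 12 (1R,2R)-1,2-dimethyl-2-[(E)-prop-1-enyl]cyclopentane-1-carboxylic acid
Product: 13 methyl (1R,2R)-1,2-dimethyl-2-[(E)-prop-1-enyl]cyclopentane-1-carboxylate
Conditions: MeI, K2CO3, DMF, rt
Reagents that add atoms: iodomethane, CI
Why: Carboxylate O-alkylation (SN2 on iodomethane) esterifies without attack at the very hindered acyl carbon and touches neither stereocentre; the ester prevents lactol formation with the aldehyde made next.

**Step 8**
Reactants: 13 methyl (1R,2R)-1,2-dimethyl-2-[(E)-prop-1-enyl]cyclopentane-1-carboxylate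
Product: 15 methyl (1R,2S)-2-formyl-1,2-dimethylcyclopentane-1-carboxylate, via secondary ozonide 14 (not isolated)
Conditions: O3, CH2Cl2, −78 °C; then PPh3, −78 °C → rt
Reagents that add atoms: ozone, [O-][O+]=O
Why: Ozonolysis with reductive work-up cleaves the only C=C bond to the aldehyde, which like the ester sits on a quaternary carbon and therefore cannot epimerise (the descriptor changes to 2S by priority only).

**Step 9**
Reactants: 15 methyl (1R,2S)-2-formyl-1,2-dimethylcyclopentane-1-carboxylate
Product: 16 methyl (1R,2R)-2-(2-methoxyethenyl)-1,2-dimethylcyclopentane-1-carboxylate (E/Z mixture)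
Conditions: Ph3P(CH2OMe)Cl, KOtBu, THF, 0 °C → rt
Reagents that add atoms: (methoxymethyl)triphenylphosphonium chloride, COC[P+](c1ccccc1)(c1ccccc1)c1ccccc1.[Cl-]
Why: Wittig reaction with methoxymethylenetriphenylphosphorane adds the missing carbon as an enol ether (masked aldehyde), tolerates α-quaternary aldehydes and leaves the hindered ester alone; the E/Z mixture is used as such because the geometry disappears in step 14.

**Step 10**
Reactants: 16 methyl (1R,2R)-2-(2-methoxyethenyl)-1,2-dimethylcyclopentane-1-carboxylate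
Product: 17 [(1R,2R)-2-(2-methoxyethenyl)-1,2-dimethylcyclopentyl]methanol
Conditions: LiAlH4, Et2O, 0 °C → rt; NaOH (aq) work-up
Reagents that add atoms: none
Why: Lithium aluminium hydride reduction of the ester gives the neopentyl alcohol; the enol ether is inert to hydride and the alkaline work-up avoids acid-catalysed addition of the new hydroxyl to it.

**Step 11**
Reactants: 17 [(1R,2R)-2-(2-methoxyethenyl)-1,2-dimethylcyclopentyl]methanol
Product: 18 (1R,2R)-2-(2-methoxyethenyl)-1,2-dimethylcyclopentane-1-carbaldehyde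
Conditions: (COCl)2, DMSO, CH2Cl2, −78 °C; Et3N, −78 → 0 °C
Reagents that add atoms: none
Why: Swern oxidation converts the primary alcohol into the aldehyde under amine-buffered conditions compatible with the enol ether, and an aldehyde on a quaternary carbon cannot epimerise.

**Step 12**
Reactants: 18 (1R,2R)-2-(2-methoxyethenyl)-1,2-dimethylcyclopentane-1-carbaldehyde; 19 1-chloro-3-methylbut-2-ene (prenyl chloride)
Product: 21 1-[(1R,2R)-2-(2-methoxyethenyl)-1,2-dimethylcyclopentyl]-4-methylpent-3-en-1-ol (carbinol epimers), via prenylbarium chloride 20 (not isolated)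
Conditions: BaI2, lithium biphenylide (2 equiv), THF, rt (active Ba); 19, −78 °C; then 18, −78 °C; aq. NH4Cl
Reagents that add atoms: none
Why: α-Selective carbonyl allylation with an allylbarium reagent: prenylbarium chloride made from active barium at −78 °C attacks aldehydes through its CH2 terminus, which should give the linear prenyl carbinol and not the reverse-prenyl isomer; the new carbinol centre is uncontrolled and is oxidised away in step 22.

**Step 13**
Reactants: 21 1-[(1R,2R)-2-(2-methoxyethenyl)-1,2-dimethylcyclopentyl]-4-methylpent-3-en-1-ol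
Product: 22 tert-butyl-[1-[(1R,2R)-2-(2-methoxyethenyl)-1,2-dimethylcyclopentyl]-4-methylpent-3-enoxy]-dimethylsilane
Conditions: TBSOTf, 2,6-lutidine (excess), CH2Cl2, −78 → 0 °C
Reagents that add atoms: tert-butyldimethylsilyl trifluoromethanesulfonate, CC(C)(C)[Si](C)(C)OS(=O)(=O)C(F)(F)F
Why: Silylation with the silyl triflate and a hindered pyridine base, the standard method for congested secondary alcohols, masks the hydroxyl so that it cannot close a six-membered lactol onto the aldehyde released in step 14, the excess base keeping the enol ether unprotonated.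

**Step 14**
Reactants: 22 tert-butyl-[1-[(1R,2R)-2-(2-methoxyethenyl)-1,2-dimethylcyclopentyl]-4-methylpent-3-enoxy]-dimethylsilane
Product: 23 2-[(1R,2R)-2-[1-[tert-butyl(dimethyl)silyl]oxy-4-methylpent-3-enyl]-1,2-dimethylcyclopentyl]acetaldehyde
Conditions: 1 M HCl, THF, 0 °C → rt
Reagents that add atoms: water, O
Why: Acid-catalysed enol ether hydrolysis (C-protonation, hydration of the oxocarbenium ion, loss of methanol) unveils the homologated aldehyde under conditions that a hindered secondary TBS ether and the trisubstituted alkene withstand.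

**Step 15**
Reactants: 24 4-methoxy-2-methylphenol
Product: 25 2-bromo-4-methoxy-6-methylphenol
Conditions: NBS, CH2Cl2, 0 °C
Reagents that add atoms: N-bromosuccinimide, O=C1CCC(=O)N1Br
Why: Electrophilic aromatic bromination: the free hydroxyl, the strongest activator, directs bromine to its single open ortho position because the para position carries the methoxy group.

**Step 16**
Reactants: 25 2-bromo-4-methoxy-6-methylphenol
Product: 26 1-bromo-2,5-dimethoxy-3-methylbenzene
Conditions: MeI, K2CO3, acetone, reflux
Reagents that add atoms: iodomethane, CI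
Why: Williamson O-methylation of the phenoxide gives a ring that is inert to butyllithium and barium reagents and can be unmasked oxidatively at the end.

**Step 17**
Reactants: 26 1-bromo-2,5-dimethoxy-3-methylbenzene; 27 1-bromo-3-methylbut-2-ene (prenyl bromide)
Product: 29 2,5-dimethoxy-1-methyl-3-(3-methylbut-2-enyl)benzene, via aryllithium 28 (not isolated)
Conditions: n-BuLi, THF, −78 °C; CuI (10 mol %), 27, −78 → 0 °C
Reagents that add atoms: none
Why: Bromine–lithium exchange followed by copper-catalysed SN2 coupling of the aryllithium with the primary allylic bromide installs the prenyl group through the unsubstituted allyl terminus.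

**Step 18**
Reactants: 29 2,5-dimethoxy-1-methyl-3-(3-methylbut-2-enyl)benzene
Product: 30 (E)-4-(2,5-dimethoxy-3-methylphenyl)-2-methylbut-2-en-1-ol
Conditions: SeO2 (0.3 equiv), t-BuOOH, salicylic acid (cat.), CH2Cl2, rt
Reagents that add atoms: selenium dioxide, O=[Se]=O (oxygen carrier); tert-butyl hydroperoxide, CC(C)(C)OO (terminal oxygen source)
Why: Riley-type selenium dioxide allylic oxidation (ene reaction, then [2,3]-sigmatropic shift) hydroxylates the methyl group trans to the chain on the more substituted alkene carbon, which defines the E geometry, and leaves the benzylic CH2 on the less substituted carbon untouched.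

**Step 19**
Reactants: 30 (E)-4-(2,5-dimethoxy-3-methylphenyl)-2-methylbut-2-en-1-ol
Product: 32 1-[(E)-4-chloro-3-methylbut-2-enyl]-2,5-dimethoxy-3-methylbenzene, via allylic mesylate 31 (not isolated)
Conditions: MsCl, 2,4,6-collidine, LiCl, DMF, 0 °C
Reagents that add atoms: lithium chloride, [Li+].[Cl-]
Why: The primary allylic mesylate formed in situ is displaced by chloride in a direct SN2 reaction, so the alkene neither migrates nor loses its E geometry.

**Step 20**
Reactants: 23 2-[(1R,2R)-2-[1-[tert-butyl(dimethyl)silyl]oxy-4-methylpent-3-enyl]-1,2-dimethylcyclopentyl]acetaldehyde; 32 1-[(E)-4-chloro-3-methylbut-2-enyl]-2,5-dimethoxy-3-methylbenzene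
Product: 34 (4E)-1-[(1R,2R)-2-[1-[tert-butyl(dimethyl)silyl]oxy-4-methylpent-3-enyl]-1,2-dimethylcyclopentyl]-6-(2,5-dimethoxy-3-methylphenyl)-4-methylhex-4-en-2-ol (carbinol epimers), via allylbarium chloride 33 (not isolated)
Conditions: BaI2, lithium biphenylide (2 equiv), THF, rt (active Ba); 32, −78 °C; then 23, −78 °C; aq. NH4Cl
Reagents that add atoms: none
Why: α-Selective carbonyl allylation with an allylbarium reagent: the allylic barium species generated at −78 °C holds its E geometry and reacts with the aldehyde through its CH2 carbon, joining the fragments with the trisubstituted alkene intact; the carbinol centre is uncontrolled and becomes a ketone in step 22.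

**Step 21**
Reactants: 34 (4E)-1-[(1R,2R)-2-[1-[tert-butyl(dimethyl)silyl]oxy-4-methylpent-3-enyl]-1,2-dimethylcyclopentyl]-6-(2,5-dimethoxy-3-methylphenyl)-4-methylhex-4-en-2-ol
Product: 35 (4E)-6-(2,5-dimethoxy-3-methylphenyl)-1-[(1R,2R)-2-(1-hydroxy-4-methylpent-3-enyl)-1,2-dimethylcyclopentyl]-4-methylhex-4-en-2-ol
Conditions: TBAF, THF, 50 °C
Reagents that add atoms: none
Why: Fluoride-mediated desilylation frees the hindered carbinol at a stage where only alkenes, aryl methyl ethers and alcohols are present, so the basic conditions can do no harm.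

**Step 22**
Reactants: 35 (4E)-6-(2,5-dimethoxy-3-methylphenyl)-1-[(1R,2R)-2-(1-hydroxy-4-methylpent-3-enyl)-1,2-dimethylcyclopentyl]-4-methylhex-4-en-2-ol
Product: 36 (4E)-6-(2,5-dimethoxy-3-methylphenyl)-1-[(1R,2R)-1,2-dimethyl-2-(4-methylpent-3-enoyl)cyclopentyl]-4-methylhex-4-en-2-one
Conditions: Dess–Martin periodinane (3 equiv), pyridine, CH2Cl2, 0 °C → rt
Reagents that add atoms: none
Why: Dess–Martin oxidation of both secondary alcohols in one operation under pyridine-buffered, near-neutral conditions should give the two β,γ-unsaturated ketones without shifting the alkenes into conjugation or closing the 1,5-diketone by aldol reaction.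

**Step 23**
Reactants: 36 (4E)-6-(2,5-dimethoxy-3-methylphenyl)-1-[(1R,2R)-1,2-dimethyl-2-(4-methylpent-3-enoyl)cyclopentyl]-4-methylhex-4-en-2-one
Product: 38 (4E)-6-(2,5-dihydroxy-3-methylphenyl)-1-[(1R,2R)-1,2-dimethyl-2-(4-methylpent-3-enoyl)cyclopentyl]-4-methylhex-4-en-2-one (target), via benzoquinone 37 (not isolated)
Conditions: CAN (2.5 equiv), MeCN/H2O, 0 °C; then Et2O, aq. Na2S2O4, rt
Reagents that add atoms: water, O
Why: Cerium(IV) oxidative demethylation of the para-dimethoxyarene to the quinone and dithionite reduction to the hydroquinone replace acidic ether cleavage, which would cyclise the ortho-allyl phenol to a chroman or isomerise the enones; trisubstituted alkenes are tolerated by this oxidant in prenylquinone chemistry.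

**Compound list**
1 | 5-chloropentan-2-one | CC(=O)CCCCl | starting material
2 | 5-chloro-2-methylpent-1-ene | CC(=C)CCCCl | intermediate
3 | diethyl methylmalonate (diethyl 2-methylpropanedioate) | CCOC(=O)C(C)C(=O)OCC | starting material
4 | diethyl 2-methyl-2-(4-methylpent-4-enyl)propanedioate | CCOC(=O)C(C)(CCCC(C)=C)C(=O)OCC | intermediate
5 | 2-methyl-2-(4-methylpent-4-enyl)propanedioic acid | OC(=O)C(C)(CCCC(C)=C)C(=O)O | intermediate
6 | 2,6-dimethylhept-6-enoic acid (racemic) | CC(=C)CCCC(C)C(=O)O | intermediate
7 | (R)-but-3-en-2-ol | C[C@@H](O)C=C | starting material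
8 | (2R)-but-3-en-2-yl 2,6-dimethylhept-6-enoate (both acyl α-epimers) | CC(=C)CCCC(C)C(=O)O[C@H](C)C=C | intermediate
9 | (9R,7Z)-3,7,9-trimethyloxacyclonon-7-en-2-one (C3 epimers) | O=C1O[C@H](C)/C=C(C)\CCCC1C | intermediate
10 | tert-butyl-dimethyl-[[(2E,7Z,9R)-3,7,9-trimethyl-4,5,6,9-tetrahydrooxonin-2-yl]oxy]silane (cyclic silyl ketene acetal of 9) | C/C1=C(\O[Si](C)(C)C(C)(C)C)O[C@H](C)/C=C(C)\CCC1 | intermediate
11 | tert-butyldimethylsilyl (1R,2R)-1,2-dimethyl-2-[(E)-prop-1-enyl]cyclopentane-1-carboxylate | CC(C)(C)[Si](C)(C)OC(=O)[C@]1(C)CCC[C@]1(C)/C=C/C | intermediate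
12 | (1R,2R)-1,2-dimethyl-2-[(E)-prop-1-enyl]cyclopentane-1-carboxylic acid (methyls cis) | OC(=O)[C@]1(C)CCC[C@]1(C)/C=C/C | intermediate
13 | methyl (1R,2R)-1,2-dimethyl-2-[(E)-prop-1-enyl]cyclopentane-1-carboxylate | COC(=O)[C@]1(C)CCC[C@]1(C)/C=C/C | intermediate
14 | methyl (1R,2S)-1,2-dimethyl-2-(5-methyl-1,2,4-trioxolan-3-yl)cyclopentane-1-carboxylate (trioxolane centres mixed) | COC(=O)[C@]1(C)CCC[C@]1(C)C2OOC(C)O2 | intermediate
15 | methyl (1R,2S)-2-formyl-1,2-dimethylcyclopentane-1-carboxylate | COC(=O)[C@]1(C)CCC[C@]1(C)C=O | intermediate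
16 | methyl (1R,2R)-2-(2-methoxyethenyl)-1,2-dimethylcyclopentane-1-carboxylate (E/Z mixture) | COC(=O)[C@]1(C)CCC[C@]1(C)C=COC | intermediate
17 | [(1R,2R)-2-(2-methoxyethenyl)-1,2-dimethylcyclopentyl]methanol | OC[C@]1(C)CCC[C@]1(C)C=COC | intermediate
18 | (1R,2R)-2-(2-methoxyethenyl)-1,2-dimethylcyclopentane-1-carbaldehyde | O=C[C@]1(C)CCC[C@]1(C)C=COC | intermediate
19 | 1-chloro-3-methylbut-2-ene (prenyl chloride) | CC(C)=CCCl | starting material
20 | chloro(3-methylbut-2-enyl)barium (prenylbarium chloride) | CC(C)=CC[Ba]Cl | intermediate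
21 | 1-[(1R,2R)-2-(2-methoxyethenyl)-1,2-dimethylcyclopentyl]-4-methylpent-3-en-1-ol (carbinol epimers) | CC(C)=CCC(O)[C@]1(C)CCC[C@]1(C)C=COC | intermediate
22 | tert-butyl-[1-[(1R,2R)-2-(2-methoxyethenyl)-1,2-dimethylcyclopentyl]-4-methylpent-3-enoxy]-dimethylsilane | CC(C)=CCC(O[Si](C)(C)C(C)(C)C)[C@]1(C)CCC[C@]1(C)C=COC | intermediate
23 | 2-[(1R,2R)-2-[1-[tert-butyl(dimethyl)silyl]oxy-4-methylpent-3-enyl]-1,2-dimethylcyclopentyl]acetaldehyde | CC(C)=CCC(O[Si](C)(C)C(C)(C)C)[C@]1(C)CCC[C@]1(C)CC=O | intermediate
24 | 4-methoxy-2-methylphenol | COc1ccc(O)c(C)c1 | starting material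
25 | 2-bromo-4-methoxy-6-methylphenol | COc1cc(C)c(O)c(Br)c1 | intermediate
26 | 1-bromo-2,5-dimethoxy-3-methylbenzene | COc1cc(C)c(OC)c(Br)c1 | intermediate
27 | 1-bromo-3-methylbut-2-ene (prenyl bromide) | CC(C)=CCBr | starting material
28 | (2,5-dimethoxy-3-methylphenyl)lithium | [Li]c1cc(OC)cc(C)c1OC | intermediate
29 | 2,5-dimethoxy-1-methyl-3-(3-methylbut-2-enyl)benzene | COc1cc(C)c(OC)c(CC=C(C)C)c1 | intermediate
30 | (E)-4-(2,5-dimethoxy-3-methylphenyl)-2-methylbut-2-en-1-ol | OC/C(C)=C/Cc1cc(OC)cc(C)c1OC | intermediate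
31 | [(E)-4-(2,5-dimethoxy-3-methylphenyl)-2-methylbut-2-enyl] methanesulfonate | CS(=O)(=O)OC/C(C)=C/Cc1cc(OC)cc(C)c1OC | intermediate
32 | 1-[(E)-4-chloro-3-methylbut-2-enyl]-2,5-dimethoxy-3-methylbenzene | ClC/C(C)=C/Cc1cc(OC)cc(C)c1OC | intermediate
33 | chloro-[(E)-4-(2,5-dimethoxy-3-methylphenyl)-2-methylbut-2-enyl]barium | Cl[Ba]C/C(C)=C/Cc1cc(OC)cc(C)c1OC | intermediate
34 | (4E)-1-[(1R,2R)-2-[1-[tert-butyl(dimethyl)silyl]oxy-4-methylpent-3-enyl]-1,2-dimethylcyclopentyl]-6-(2,5-dimethoxy-3-methylphenyl)-4-methylhex-4-en-2-ol (carbinol epimers) | CC(C)=CCC(O[Si](C)(C)C(C)(C)C)[C@]1(C)CCC[C@]1(C)CC(O)C/C(C)=C/Cc1cc(OC)cc(C)c1OC | intermediate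
35 | (4E)-6-(2,5-dimethoxy-3-methylphenyl)-1-[(1R,2R)-2-(1-hydroxy-4-methylpent-3-enyl)-1,2-dimethylcyclopentyl]-4-methylhex-4-en-2-ol | CC(C)=CCC(O)[C@]1(C)CCC[C@]1(C)CC(O)C/C(C)=C/Cc1cc(OC)cc(C)c1OC | intermediate
36 | (4E)-6-(2,5-dimethoxy-3-methylphenyl)-1-[(1R,2R)-1,2-dimethyl-2-(4-methylpent-3-enoyl)cyclopentyl]-4-methylhex-4-en-2-one | CC(C)=CCC(=O)[C@]1(C)CCC[C@]1(C)CC(=O)C/C(C)=C/Cc1cc(OC)cc(C)c1OC | intermediate
37 | 2-[(2E)-6-[(1R,2R)-1,2-dimethyl-2-(4-methylpent-3-enoyl)cyclopentyl]-3-methyl-5-oxohex-2-enyl]-6-methylcyclohexa-2,5-diene-1,4-dione | CC(C)=CCC(=O)[C@]1(C)CCC[C@]1(C)CC(=O)C/C(C)=C/CC1=CC(=O)C=C(C)C1=O | intermediate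
38 | (4E)-6-(2,5-dihydroxy-3-methylphenyl)-1-[(1R,2R)-1,2-dimethyl-2-(4-methylpent-3-enoyl)cyclopentyl]-4-methylhex-4-en-2-one | CC(C)=CCC(=O)[C@]1(C)CCC[C@]1(C)CC(=O)C/C(C)=C/Cc1cc(O)cc(C)c1O | target

**Step count.** Total: 23 steps (18 in the main line, 5 for the aryl allyl chloride). Longest linear sequence: 18 steps (steps 1–14 and 20–23).

**Steps most likely to fail**

1. Step 6 (key step). The carbinol methyl may partly take the inside position of the boat; this would show up as Z-propenyl acid of opposite ring configuration and would lower the enantiopurity after step 8. The lactone enolate may also fragment before it is silylated, or the strained boat may be reached only at temperatures at which the ketene acetal decomposes. Fallback: the two quaternary centres are made by an intramolecular ketene–alkene [2+2] cycloaddition. It sets out from acid 6. Oxalyl chloride gives 2,6-dimethylhept-6-enoyl chloride F1. Triethylamine in refluxing toluene generates the ketene 2,6-dimethylhepta-1,6-dien-1-one F2, which should close to racemic cis-1,5-dimethylbicyclo[3.2.0]heptan-6-one F3; the cis ring fusion is obligatory, so the methyls are cis. LDA/TMSCl gives trimethyl-[(1,5-dimethylbicyclo[3.2.0]hept-6-en-6-yl)oxy]silane F4. Ozonolysis with dimethyl sulfide work-up cleaves the enol ether to racemic cis-2-formyl-1,2-dimethylcyclopentane-1-carboxylic acid F5. Crystallisation of its cinchonine or cinchonidine salt (alkaloid chosen to match the required enantiomer) should deliver (1R,2S)-2-formyl-1,2-dimethylcyclopentane-1-carboxylic acid F6. Methyl iodide/K2CO3 then returns to the route at aldehyde ester 15.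

2. Step 5. Intermolecular metathesis (dimers, oligomers) may outrun closure of the strained nine-membered ring, or the catalyst may fail to engage the 1,1-disubstituted alkene. Fallback: the Z-alkene is made by cross-coupling and the ring is closed at the ester bond. It sets out from 3. Allylation (NaOEt, allyl bromide) gives diethyl 2-methyl-2-(prop-2-enyl)propanedioate F7, and Krapcho dealkoxycarbonylation (LiCl, wet DMSO, 160 °C) gives ethyl 2-methylpent-4-enoate F8. Commercial (R)-but-3-yn-2-ol is C-methylated (n-BuLi 2 equiv, MeI) to (R)-pent-3-yn-2-ol F9. Red-Al, then iodine, gives (2R,3Z)-4-iodopent-3-en-2-ol F10 by hydroxyl-directed trans-hydroalumination. Hydroboration of F8 with 9-BBN gives ethyl 5-(9-borabicyclo[3.3.1]nonan-9-yl)-2-methylpentanoate F11. Its B-alkyl Suzuki coupling with F10 (Pd(dppf)Cl2, Cs2CO3, DMF/H2O) should give, with retention of alkene geometry, ethyl (6Z,8R)-8-hydroxy-2,6-dimethylnon-6-enoate F12. LiOH gives (6Z,8R)-8-hydroxy-2,6-dimethylnon-6-enoic acid F13. Yamaguchi lactonisation at high dilution, which leaves the carbinol C–O bond untouched, returns to the route at lactone 9.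

3. Step 20. The allylbarium may attack through its γ-carbon or scramble its E geometry if it warms during formation, and the allylic chloride may undergo Wurtz-type coupling on the metal. Fallback: a sulfone-stabilised carbanion fixes the site of attack. It sets out from chloride 32 and aldehyde 23. Sodium benzenesulfinate in DMF gives [(E)-4-(2,5-dimethoxy-3-methylphenyl)-2-methylbut-2-enyl]sulfonylbenzene F14. Its lithio derivative (n-BuLi, THF, −78 °C) adds to 23 through the sulfonyl-bearing carbon to give (4E)-3-(benzenesulfonyl)-1-[(1R,2R)-2-[1-[tert-butyl(dimethyl)silyl]oxy-4-methylpent-3-enyl]-1,2-dimethylcyclopentyl]-6-(2,5-dimethoxy-3-methylphenyl)-4-methylhex-4-en-2-ol F15. TBAF gives (4E)-3-(benzenesulfonyl)-6-(2,5-dimethoxy-3-methylphenyl)-1-[(1R,2R)-2-(1-hydroxy-4-methylpent-3-enyl)-1,2-dimethylcyclopentyl]-4-methylhex-4-en-2-ol F16. Dess–Martin oxidation gives (4E)-3-(benzenesulfonyl)-6-(2,5-dimethoxy-3-methylphenyl)-1-[(1R,2R)-1,2-dimethyl-2-(4-methylpent-3-enoyl)cyclopentyl]-4-methylhex-4-en-2-one F17. Samarium diiodide (THF/MeOH, −78 °C) removes the sulfonyl group with α-protonation of the dienolate and returns to the route at diketone 36.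

**Further compounds**
F1 | step 6 | 2,6-dimethylhept-6-enoyl chloride (racemic) | CC(=C)CCCC(C)C(Cl)=O
F2 | step 6 | 2,6-dimethylhepta-1,6-dien-1-one (ketene) | CC(=C)CCCC(C)=C=O
F3 | step 6 | cis-1,5-dimethylbicyclo[3.2.0]heptan-6-one (racemic) | O=C1CC2(C)CCCC12C
F4 | step 6 | trimethyl-[(1,5-dimethylbicyclo[3.2.0]hept-6-en-6-yl)oxy]silane (racemic, cis) | C[Si](C)(C)OC1=CC2(C)CCCC12C
F5 | step 6 | cis-2-formyl-1,2-dimethylcyclopentane-1-carboxylic acid (racemic) | OC(=O)C1(C)CCCC1(C)C=O
F6 | step 6 | (1R,2S)-2-formyl-1,2-dimethylcyclopentane-1-carboxylic acid | OC(=O)[C@]1(C)CCC[C@]1(C)C=O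
F7 | step 5 | diethyl 2-methyl-2-(prop-2-enyl)propanedioate | CCOC(=O)C(C)(CC=C)C(=O)OCC
F8 | step 5 | ethyl 2-methylpent-4-enoate (racemic) | CCOC(=O)C(C)CC=C
F9 | step 5 | (R)-pent-3-yn-2-ol | C[C@@H](O)C#CC
F10 | step 5 | (2R,3Z)-4-iodopent-3-en-2-ol | C[C@@H](O)/C=C(/C)I
F11 | step 5 | ethyl 5-(9-borabicyclo[3.3.1]nonan-9-yl)-2-methylpentanoate | CCOC(=O)C(C)CCCB1C2CCCC1CCC2
F12 | step 5 | ethyl (6Z,8R)-8-hydroxy-2,6-dimethylnon-6-enoate (C2 epimers) | CCOC(=O)C(C)CCC/C(C)=C\[C@@H](C)O
F13 | step 5 | (6Z,8R)-8-hydroxy-2,6-dimethylnon-6-enoic acid (C2 epimers) | OC(=O)C(C)CCC/C(C)=C\[C@@H](C)O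
F14 | step 20 | [(E)-4-(2,5-dimethoxy-3-methylphenyl)-2-methylbut-2-enyl]sulfonylbenzene | O=S(=O)(C/C(C)=C/Cc1cc(OC)cc(C)c1OC)c1ccccc1
F15 | step 20 | (4E)-3-(benzenesulfonyl)-1-[(1R,2R)-2-[1-[tert-butyl(dimethyl)silyl]oxy-4-methylpent-3-enyl]-1,2-dimethylcyclopentyl]-6-(2,5-dimethoxy-3-methylphenyl)-4-methylhex-4-en-2-ol | CC(C)=CCC(O[Si](C)(C)C(C)(C)C)[C@]1(C)CCC[C@]1(C)CC(O)C(/C(C)=C/Cc1cc(OC)cc(C)c1OC)S(=O)(=O)c1ccccc1
F16 | step 20 | (4E)-3-(benzenesulfonyl)-6-(2,5-dimethoxy-3-methylphenyl)-1-[(1R,2R)-2-(1-hydroxy-4-methylpent-3-enyl)-1,2-dimethylcyclopentyl]-4-methylhex-4-en-2-ol | CC(C)=CCC(O)[C@]1(C)CCC[C@]1(C)CC(O)C(/C(C)=C/Cc1cc(OC)cc(C)c1OC)S(=O)(=O)c1ccccc1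
F17 | step 20 | (4E)-3-(benzenesulfonyl)-6-(2,5-dimethoxy-3-methylphenyl)-1-[(1R,2R)-1,2-dimethyl-2-(4-methylpent-3-enoyl)cyclopentyl]-4-methylhex-4-en-2-one | CC(C)=CCC(=O)[C@]1(C)CCC[C@]1(C)CC(=O)C(/C(C)=C/Cc1cc(OC)cc(C)c1OC)S(=O)(=O)c1ccccc1
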